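Hours of run mean little in these flasks until they are counted in half-lives of the target.

    starting material + partner ⇌ target (K1 = 250 M⁻¹, k1 = 0.64 M⁻¹ s⁻¹, Ea1 = 56.0 kJ mol⁻¹, ΔH1 = −27.0 kJ mol⁻¹)
    starting material + partner ⇌ isomer of the product (K2 = 8600 M⁻¹, k2 = 0.33 M⁻¹ s⁻¹, Ea2 = 54.0 kJ mol⁻¹, ΔH2 = −14.0 kJ mol⁻¹)
    target + free catalyst ⇌ isomer of the product + free catalyst, rate k3*[free catalyst]*[target] forward; the back reaction follows from the equilibrium constant (k3 = 0.28 M⁻¹ s⁻¹, Ea3 = 62.0 kJ mol⁻¹)
    starting material + target → side product (k4 = 0.0062 M⁻¹ s⁻¹, Ea4 = 68.0 kJ mol⁻¹)
    free catalyst → spent catalyst (k5 = 2.5 × 10⁻⁴ s⁻¹, Ea5 = 102 kJ mol⁻¹)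
    2 partner → self-condensation product (k6 = 0.0068 M⁻¹ s⁻¹, Ea6 = 67.0 kJ mol⁻¹)
    (constants at 20 °C)

| flask | starting material | partner | free catalyst | time | remark | temperature |
|---|---|---|---|---|---|---|
| green | 0.020 M | 0.900 equiv | 4.8 mol% | 6.0 h | at −20 °C until 80 min, from then on at 20 °C |  |
| ochre | 0.020 M | 0.900 equiv | 4.8 mol% | 6.0 h |  | 0 °C |
| blue | 0.020 M | 0.900 equiv | 4.8 mol% | 6.0 h |  | 20 °C |
| grey | 0.020 M | 0.900 equiv | 4.8 mol% | 6.0 h |  | −20 °C |

- percentages count the starting material that a species holds: one side product counts as two
- where a step has two of a species, its rate is k times that concentration squared, and two are used at each turn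
- all constants are for 20 °C and move with temperature by the activation energies and enthalpies

1. the best flask by amount of target, in percent of the starting material charged; "all alike" if 1.5 percentage points covers them all (green / ochre / blue / grey / all alike)
2. amount of target at the end, in percent of the starting material charged, green
3. amount of target at the end, in percent of the starting material charged, ochre
4. amount of target at the end, in percent of the starting material charged, blue
5. amount of target at the end, in percent of the starting material charged, grey

Minutes of a short meeting before the runs; the secretary's reckoning is mine.

The chair asked what a flask can hold. The kineticist answered that the partner is the limiting reagent at 0.900 equiv, so target and isomer of the product share that charge, split by their forward steps. In grey the first step outruns the second by r = 1.70, which gives a kinetic ceiling of 56.7% target.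

The process chemist objected that target does not stay, since it falls back by the first step and free catalyst turns it over by the third. I proposed one clock for both. Fallen-back target returns as isomer of the product in the proportion of the second forward step to both forward steps, so the loss constant is k_r/(1 + r) + k_c. Here k_r is the back constant of the first step, 0.0424 h⁻¹ in grey, and k_c is the third step's constant times free catalyst, 0.0174 h⁻¹ there. The drain half-life t_d, ln 2 over that loss constant, is 21.0 h in grey.

The chair asked what the fall heads for. I said an equilibrium level under thermodynamic control, estimated as the partner's charge divided by one plus the third step's equilibrium constant. That constant is 14.8 in grey, so the estimated level there is 5.69%. I took the excess of ceiling over that level to halve once per t_d.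

Grey's run is 0.286 half-lives, which gives 47.5%. Ochre has r = 1.83, ceiling 58.2%, equilibrium level 3.71% and t_d 1.65 h, so I put it at 8.10%.

Blue's t_d, with free catalyst at its charge, is 10.1 min, so I put blue at its equilibrium level, 2.54%. Free catalyst has a half-life of 46.2 min at 20 °C, so I counted green's warm stretch after 80 min by the fall-back term alone, whose half-life is 13.3 min. That stretch holds 21.1 of those half-lives, so I gave green the same level, 2.54%. The meeting ranked grey first.

The forecast gave green 2.4%, ochre 6.5%, blue 2.4% and grey 41%, with grey best, holding that at the cold end “both reversion and catalysed isomerisation are almost frozen”; its grey stands below my reckoning.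

The simulation gives green 2.27%, ochre 8.36%, blue 2.25% and grey 43.7%, with grey best; grey ends below my reckoning. A flask like blue kept at −5 °C has r = 1.80 and t_d 3.04 h, shorter than grey's 21.0 h and longer than blue's 10.1 min. With its equilibrium level of 4.11%, the same halving gives 17.8%. That neighbour ended with 16.7% target.

The constants used here were drawn at random within sensible limits; what happens was integrated by code.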